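**Retrosynthetic overview**
1. Target 8 ⇐ benzyl β-keto ester 6 by one-pot hydrogenolysis of all three benzyl groups and loss of CO2.
2. 6 ⇐ crossed Claisen condensation of the enolate of benzyl 3,5-bis(benzyloxy)phenylacetate 2 with palmitoyl chloride 3; this makes the benzylic-carbon-to-ketone-carbon bond (C1–C2 of the heptadecanone).
3. 2 ⇐ 3,5-dihydroxyphenylacetic acid 1 by one-pot tribenzylation.
4. No ring is formed: the benzene ring is bought intact in 1.

Assumption: the target SMILES has no stereocentre and no stereogenic double bond, so the compound is achiral and no stereocontrol is needed.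

**Route**

Step 1
Reactants: 1 2-(3,5-dihydroxyphenyl)acetic acid
Product: 2 benzyl 2-[3,5-bis(benzyloxy)phenyl]acetate
Conditions: BnBr (3.5 equiv), K2CO3 (4 equiv), DMF, 60 °C, 12 h
Reagents that add atoms: benzyl bromide, BrCc1ccccc1
Why: Williamson ether synthesis on both phenoxides and SN2 O-alkylation of the carboxylate run together, while K2CO3 is too weak to enolise the arylacetate, so C-benzylation does not compete; no stereocentre is involved.

Step 2
Reactants: 2 benzyl 2-[3,5-bis(benzyloxy)phenyl]acetate; 3 hexadecanoyl chloride (palmitoyl chloride)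
Product: 6 benzyl 2-[3,5-bis(benzyloxy)phenyl]-3-oxooctadecanoate, via lithium enolate of the ester 4 (not isolated), via lithium enolate of the keto ester 5 (not isolated)
Conditions: LiN(SiMe3)2 (2.1 equiv), THF, −78 °C, 45 min; then 3 (1.05 equiv), −78 → 0 °C; 1 M HCl quench
Reagents that add atoms: none
Why: Crossed Claisen condensation in which the preformed aryl-stabilised enolate 4 is C-acylated by 3 and the second equivalent of base traps the more acidic β-keto ester as enolate 5, which blocks diacylation and retro-Claisen cleavage; the new C2 stereocentre forms racemic and is erased in step 3.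

Step 3
Reactants: 6 benzyl 2-[3,5-bis(benzyloxy)phenyl]-3-oxooctadecanoate
Product: 8 1-(3,5-dihydroxyphenyl)heptadecan-2-one, via keto acid 7 (not isolated)
Conditions: H2 (1 atm), 10% Pd/C, EtOAc–EtOH 1:1, rt, 6 h; filter; 50 °C, 1 h
Reagents that add atoms: none
Why: Catalytic hydrogenolysis cleaves both benzyl ethers and the benzyl ester, and the freed α-aryl β-keto acid 7 loses CO2 through the cyclic six-membered transition state on gentle warming (decarboxylative ketone synthesis), the unconjugated ketone being inert to Pd/C at 1 atm; no stereocentre remains.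

**Compound list**
1 | 2-(3,5-dihydroxyphenyl)acetic acid | OC(=O)Cc1cc(O)cc(O)c1 | starting material
2 | benzyl 2-[3,5-bis(benzyloxy)phenyl]acetate | O=C(Cc1cc(OCc2ccccc2)cc(OCc2ccccc2)c1)OCc1ccccc1 | intermediate
3 | hexadecanoyl chloride (palmitoyl chloride) | CCCCCCCCCCCCCCCC(Cl)=O | starting material
4 | lithium enolate of 2 (geometry inconsequential; not isolated) | [Li+].[O-]C(OCc1ccccc1)=Cc1cc(OCc2ccccc2)cc(OCc2ccccc2)c1 | intermediate
5 | lithium enolate of 6 (not isolated) | [Li+].CCCCCCCCCCCCCCCC([O-])=C(C(=O)OCc1ccccc1)c1cc(OCc2ccccc2)cc(OCc2ccccc2)c1 | intermediate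
6 | benzyl 2-[3,5-bis(benzyloxy)phenyl]-3-oxooctadecanoate (racemic at C2, largely enolised) | CCCCCCCCCCCCCCCC(=O)C(C(=O)OCc1ccccc1)c1cc(OCc2ccccc2)cc(OCc2ccccc2)c1 | intermediate
7 | 2-(3,5-dihydroxyphenyl)-3-oxooctadecanoic acid (not isolated) | CCCCCCCCCCCCCCCC(=O)C(C(=O)O)c1cc(O)cc(O)c1 | intermediate
8 | 1-(3,5-dihydroxyphenyl)heptadecan-2-one | CCCCCCCCCCCCCCCC(=O)Cc1cc(O)cc(O)c1 | target

**Totals**
Total step count: 3. Longest linear sequence: 3 steps (1 → 2 → 6 → 8; compound 3 is bought and enters at step 2).

**Steps most likely to fail, with fallbacks**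

Step 2 (most at risk). The excess amide base can attack the acid chloride, and O-acylation or diacylation of the enolate can lower the yield. The fallback sets out from 2 and comes back at 6, replacing the acylation by an aldol addition followed by oxidation. Enolate 4 is generated as before with 1.1 equiv of LiN(SiMe3)2 in THF at −78 °C and treated with commercial hexadecanal (CCCCCCCCCCCCCCCC=O). Quenching with aqueous NH4Cl gives benzyl 2-[3,5-bis(benzyloxy)phenyl]-3-hydroxyoctadecanoate F2 as an inconsequential mixture of diastereomers. Oxidation of this secondary alcohol with Dess–Martin periodinane and NaHCO3 in CH2Cl2 at 0 °C to rt gives 6.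

Step 3. Debenzylation may stall, or the ketone may be partly reduced on prolonged exposure. The fallback sets out from 6 and comes back at 8, separating the decarboxylation from the deprotection and avoiding hydrogen altogether. Krapcho dealkoxycarbonylation of 6 with LiCl in wet DMSO at 140 °C gives 1-[3,5-bis(benzyloxy)phenyl]heptadecan-2-one F3. The two aryl benzyl ethers are then cleaved with BCl3 and pentamethylbenzene as the benzyl-cation scavenger in CH2Cl2 at −78 °C, giving 8 after aqueous work-up.

Step 1. Forcing three alkylations in one pot can leave partly benzylated mixtures or give a little C-benzylation of the electron-rich ring. The fallback sets out from 1 and comes back at 2, installing the ester and the ethers separately, the ethers under neutral conditions. Selective carboxylate alkylation of 1 with 1.05 equiv of BnBr and KHCO3 in DMF at rt gives benzyl 2-(3,5-dihydroxyphenyl)acetate F1. A double Mitsunobu etherification of the two phenols with benzyl alcohol, PPh3 and diisopropyl azodicarboxylate in THF at 0 °C to rt then gives 2.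

**Further compounds**
F1 | step 1 | benzyl 2-(3,5-dihydroxyphenyl)acetate | O=C(Cc1cc(O)cc(O)c1)OCc1ccccc1
F2 | step 2 | benzyl 2-[3,5-bis(benzyloxy)phenyl]-3-hydroxyoctadecanoate (mixture of diastereomers) | CCCCCCCCCCCCCCCC(O)C(C(=O)OCc1ccccc1)c1cc(OCc2ccccc2)cc(OCc2ccccc2)c1
F3 | step 3 | 1-[3,5-bis(benzyloxy)phenyl]heptadecan-2-one | CCCCCCCCCCCCCCCC(=O)Cc1cc(OCc2ccccc2)cc(OCc2ccccc2)c1
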